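The numbers in the tables come from a simulation from invented constants, and the scatter is random.

A small charge of reagent, 0.093 equiv in the green run, gives 5.6% target at 8.00 min, while a charge 32.3 times as large, in the teal run, gives 7.7% at 8.00 min. Substrate meanwhile stands at 21.7% in green and 23.6% in teal.

all flasks: substrate 16 mM

|  | reagent | remark | time |
|---|---|---|---|
| green | 0.093 equiv | run made earlier |  |
| teal | 3 equiv | run made earlier |  |
| beta | 0.0800 equiv |  | 15 min |
| epsilon | 0.250 equiv |  | 15 min |
| delta | 0.800 equiv |  | 15 min |
| gamma | 2.00 equiv |  | 15 min |

| run | time / min | target / % | substrate / % |
|---|---|---|---|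
| green | 1.00 | 0 | 83.7 |
| green | 2.50 | 0.2 | 61.7 |
| green | 5.00 | 2.9 | 38.5 |
| green | 8.00 | 5.6 | 21.7 |
| teal | 2.00 | 2.7 | 67.5 |
| teal | 4.00 | 1.2 | 46.9 |
| teal | 6.00 | 5.9 | 31.3 |
| teal | 8.00 | 7.7 | 23.6 |

(standard deviation of a reading: 1 percentage point)

- amount of target at the end, in percent of the substrate charged for beta, epsilon, delta, gamma, in this order
- how that number moves from the first to the last of them (rises all the way / falls all the way / rises, then falls / hardly changes / falls, then rises)

- on the list of suspects stand: reagent + intermediate B <-> intermediate C; substrate -> intermediate A; intermediate B <-> target; reagent + target -> over-reaction product; reagent + intermediate A -> intermediate B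
- "hardly changes" means that all values lie within two and a half points (for a concentration: within two and a half percent of the largest)

I clear this up by treating the two runs differently. In green, reagent is the limiting reagent: the suspected steps make one target per reagent, so green's ceiling is 9.30%. The gap below that ceiling is 6.40% at 5.00 min and 3.70% at 8.00 min, so it closes at 0.183 /min, a reading left loose by the scatter. Running that gap on to 15 min, I get the target per equivalent at the asked time, 88.9%. In teal, target at 8.00 min lies far below the charge, so there the excess reagent must be holding intermediate B as intermediate C or destroying target.

My first round multiplies by the charge: 7.11% for beta, 22.2% for epsilon, 71.1% for delta, 178% for gamma. Putting that back in, gamma's figure is more than the substrate charged, and gamma's charge lies nearer teal's than green's. So on the second round I keep beta and epsilon, take delta's figure as a ceiling, and expect a rise, then a fall.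

The forecast gives 6.8%, 20%, 52%, 28%, rises, then falls, reasoning that “Excess reagent must therefore hold B as C, or destroy target”.

The flask gives 7.08%, 20.9%, 47.7%, 28.1%: rises, then falls.

    reagent + intermediate B ⇌ intermediate C (K = 140 /M, k = 0.640 /M/s)
    substrate → intermediate A (k = 0.00320 /s)
    intermediate B ⇌ target (K = 46.0, k = 0.00360 /s)
    reagent + target → over-reaction product (k = 0.130 /M/s)
    reagent + intermediate A → intermediate B (k = 1.20 /M/s)

Beta's target per equivalent comes to 88.5%, against my 88.9%. At 15.0 min in beta, reagent is used on intermediate A 190 times as fast as on intermediate B (forward step alone), and target's half-life against over-reaction, 69 min with [reagent] as charged, is long against 15 min. Beta ends with 0.0126% intermediate C and 0.0217% over-reaction product. Epsilon, the second flask, gives 83.6% target per equivalent of its own charge, against the same 88.9%, with 0.149% intermediate C.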